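The upper, ent-epicatechin-type pyran ring C is disconnected at C2–C3. Because C2 is both benzylic to ring B and bonded to the ring oxygen O1, ring B and C2 can be carried as a plain 3,4-bis(benzyloxy)benzyl ether on an ortho oxygen of a symmetric ring A diazomethyl ketone. Rh2(S-DOSP)4-catalysed insertion of the C3 carbenoid into that ether C–H bond closes ring C and sets C2 in one operation. The resulting (2R)-flavanone is joined at C4 to an 8-lithiated epicatechin-4β-ol unit; hydroboration anti to the C2 aryl group, oxidation and hydride reduction then give the all-cis upper unit, and desilylation and hydrogenolysis free the target.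

Key step: step 3

Remark: the (S)-prolinate catalyst of step 3 is assumed to give the 2R flavanone; should a test run show the opposite sense, the mirror-image catalyst Rh2(R-DOSP)4 is used with no other change.

Abbreviations: Bn = benzyl; DBB = 3,4-bis(benzyloxy)benzyl; TBS = tert-butyldimethylsilyl. Target 20 is ent-epicatechin-(4β→8)-epicatechin-4β-ol: upper unit 2S,3S with the C4 aryl bond cis to the C3 hydroxyl and the C2 aryl group; lower unit 2R,3R,4S (2,3-cis-3,4-trans).

Step 1
Reactants: 1 2',4',6'-trihydroxyacetophenone; 2 3,4-bis(benzyloxy)benzyl chloride (3.3 equiv in total, three of them incorporated)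
Product: 3 2',4',6'-tris(DBB-oxy)acetophenone, that is 1-{2,4,6-tris[(3,4-bis(benzyloxy)phenyl)methoxy]phenyl}ethan-1-one
Conditions: K2CO3, Bu4NI (cat.), DMF, 60 °C
Reagents that add atoms: 3,4-bis(benzyloxy)benzyl chloride 2 (second equivalent), ClCc1ccc(OCc2ccccc2)c(OCc2ccccc2)c1; 3,4-bis(benzyloxy)benzyl chloride 2 (third equivalent), ClCc1ccc(OCc2ccccc2)c(OCc2ccccc2)c1
Why: Threefold Williamson ether synthesis: the benzylic chloride, activated in situ as the iodide, should alkylate all three phenoxides of the acyl-deactivated phloroglucinol ring on oxygen, so that three molecules of 2 are incorporated per molecule of 1, and no stereocenter is formed.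

Step 2
Reactants: 3 2',4',6'-tris(DBB-oxy)acetophenone
Product: 5 2-diazo-1-[2,4,6-tris(DBB-oxy)phenyl]ethan-1-one, via trifluoroacetyl diketone 4 (not isolated)
Conditions: LiN(SiMe3)2, THF, −78 °C; CF3CO2CH2CF3; aq HCl work-up; then MsN3, Et3N, H2O, MeCN, 23 °C
Reagents that add atoms: methanesulfonyl azide, CS(=O)(=O)N=[N+]=[N-]
Why: Deacylative (Regitz-type) diazo transfer: Claisen trifluoroacetylation of the lithium enolate turns the hindered methyl ketone into a 1,3-diketone that accepts the diazo group from the sulfonyl azide and then sheds the trifluoroacetyl group as the N-mesyl amide, so that a terminal diazo ketone results without any stereocenter.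

Step 3
Reactants: 5 2-diazo-1-[2,4,6-tris(DBB-oxy)phenyl]ethan-1-one
Product: 6 (2R)-3',4'-bis(benzyloxy)-5,7-bis(DBB-oxy)flavanone, that is (2R)-2-[3,4-bis(benzyloxy)phenyl]-5,7-bis(DBB-oxy)chroman-4-one
Conditions: Rh2(S-DOSP)4 [dirhodium tetrakis((S)-N-(4-dodecylphenylsulfonyl)prolinate)] (1 mol%), CH2Cl2, slow addition of 5, 0 → 23 °C
Reagents that add atoms: none
Why: Rh2(S-DOSP)4 should convert the diazo ketone into an electrophilic rhodium carbenoid at C3, which inserts through a concerted, hydride-transfer-like three-centre transition state into a C–H bond of the ortho ArO–CH2–aryl ether, a bond made hydridic by the O1 lone pair and the 3,4-dialkoxyphenyl ring, so that the C2–C3 bond and the new C3–H bond form together and N2 is the only by-product. The closest known reaction is the intramolecular C–H insertion of 2-alkoxyphenyl α-diazo ketones under chiral Rh2(O2CR)4 catalysis, which gives chroman-4-ones. Ring C closes as a six-membered ring by 1,6-insertion through a chair-like transition state with the aryl group pseudo-equatorial. The only new stereocenter, C2, is set by the catalyst, whose chiral prolinate ligands differentiate the two enantiotopic benzylic hydrogens; any minor enantiomer would later show up as a separable diastereomer once the enantiopure lower unit is attached. The step needs C–H insertion to win over oxonium ylide formation at O1 followed by a [1,2]-benzyl (Stevens) shift to a benzofuranone, and over carbenoid dimerisation; the low basicity of the aryl ether oxygen next to the acyl group, the doubly activated C–H bond, the bulky carboxylate ligands, the non-coordinating solvent and slow addition are relied on for this. Regiochemistry is no issue, because the two ortho ethers of the symmetric ring A are identical and lead to the same product.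

Step 4
Reactants: 7 (−)-epicatechin
Product: 8 5,7,3',4'-tetra-O-benzyl-(−)-epicatechin (2R,3R)
Conditions: BnBr, K2CO3, DMF, −20 → 23 °C
Reagents that add atoms: benzyl bromide, BrCc1ccccc1
Why: Williamson ether synthesis that is selective for the four acidic phenols over the secondary C3 alcohol under carbonate conditions, the low temperature keeping C-benzylation and base-induced C2 epimerisation down, so that both stereocenters of the natural product are carried over unchanged.

Step 5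
Reactants: 8 5,7,3',4'-tetra-O-benzyl-(−)-epicatechin
Product: 9 8-bromo-5,7,3',4'-tetra-O-benzyl-(−)-epicatechin
Conditions: N-bromosuccinimide, CH2Cl2, −78 → 0 °C
Reagents that add atoms: N-bromosuccinimide, O=C1CCC(=O)N1Br
Why: Electrophilic aromatic bromination: N-bromosuccinimide should attack ring A, the most electron-rich arene, at C8 as is usual for 5,7-di-O-benzyl flavan-3-ols, and no stereocenter is touched.

Step 6
Reactants: 9 8-bromo-5,7,3',4'-tetra-O-benzyl-(−)-epicatechin
Product: 10 8-bromo-5,7,3',4'-tetra-O-benzylepicatechin-4β-ol, the (2R,3R,4S)-flavan-3,4-diol (2,3-cis-3,4-trans)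
Conditions: DDQ (1.5 equiv), CH2Cl2–H2O (18:1), 23 °C
Reagents that add atoms: water, O
Why: DDQ-mediated benzylic oxidation: hydride abstraction from C4 gives the ring A-stabilised benzylic cation (quinone methide-type), which water captures on the face opposite the axial C3 hydroxyl and the C2 aryl group, setting C4 as 4β (3,4-trans), while the C8 bromine blocks self-condensation of this electrophile.

Step 7
Reactants: 10 8-bromo-5,7,3',4'-tetra-O-benzylepicatechin-4β-ol
Product: 11 8-bromo-5,7,3',4'-tetra-O-benzyl-3,4-bis-O-TBS-epicatechin-4β-ol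
Conditions: TBSOTf, 2,6-lutidine, CH2Cl2, −78 → 0 °C
Reagents that add atoms: tert-butyldimethylsilyl trifluoromethanesulfonate, CC(C)(C)[Si](C)(C)OS(=O)(=O)C(F)(F)F
Why: Silyl ether formation with the reactive silyl triflate and a hindered pyridine base, which should silylate both the axial C3 and the benzylic C4 hydroxyl without ionising C4 and leaves all stereocenters as they are.

Step 8
Reactants: 11 8-bromo-5,7,3',4'-tetra-O-benzyl-3,4-bis-O-TBS-epicatechin-4β-ol; 6 (2R)-3',4'-bis(benzyloxy)-5,7-bis(DBB-oxy)flavanone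
Product: 13 (2R)-3',4'-bis(benzyloxy)-5,7-bis(DBB-oxy)-4-(lower unit-8-yl)flavan-4-ol (lower unit = the flavan of 11 bonded through C8; both C4 epimers acceptable), via 8-lithio lower unit 12 (not isolated)
Conditions: t-BuLi (2.1 equiv), THF, −78 °C; then 6, −78 → −40 °C; H2O
Reagents that add atoms: none
Why: Bromine–lithium exchange followed by 1,2-addition of the aryllithium to the C4 ketone, a union known for 8-lithiated flavan-3-ol ethers and flavan-4-ones; the new carbinol center at C4 need not be controlled because it is removed in step 9, and the low temperature is meant to keep the C2 center from being lost through enolisation and ring opening.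

Step 9
Reactants: 13 tertiary C4 alcohol
Product: 14 (2R)-3',4'-bis(benzyloxy)-5,7-bis(DBB-oxy)-4-(lower unit-8-yl)flav-3-ene (2H-chromene with the C3=C4 double bond)
Conditions: methyl N-(triethylammoniosulfonyl)carbamate (Burgess reagent), THF, 50 °C
Reagents that add atoms: none
Why: Dehydration of the tertiary, doubly benzylic alcohol through its sulfamate ester (syn-elimination or ionisation), for which only the C3 hydrogens are available, so that the C3=C4 double bond forms under neutral conditions that spare the silyl ethers, the benzylic ethers and C2.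

Step 10
Reactants: 14 4-aryl-flav-3-ene
Product: 16 (2S,3R)-2,3-trans-3,4-trans-3',4'-bis(benzyloxy)-5,7-bis(DBB-oxy)-4-(lower unit-8-yl)flavan-3-ol (C4 aryl cis to the C2 aryl), via C3 alkylborane 15 (not isolated)
Conditions: BH3·THF, THF, 0 → 23 °C; then NaOH, H2O2, 0 → 23 °C
Reagents that add atoms: hydrogen peroxide, OO
Why: Hydroboration–oxidation: borane should add syn across C3=C4 with boron at the less substituted C3 and from the face opposite the adjacent C2 aryl group, and stereoretentive oxidation then gives the 2,3-trans alcohol with the C4 hydrogen on the same face, which places the C4 aryl substituent cis to the C2 aryl group and thereby sets C4.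

Step 11
Reactants: 16 2,3-trans-3,4-trans flavan-3-ol
Product: 17 (2S)-2,4-cis-3',4'-bis(benzyloxy)-5,7-bis(DBB-oxy)-4-(lower unit-8-yl)flavan-3-one
Conditions: Dess–Martin periodinane, NaHCO3, CH2Cl2, 0 → 23 °C
Reagents that add atoms: none
Why: Dess–Martin oxidation of the secondary alcohol under buffered, nearly neutral conditions, chosen so that the enolisable C2 and C4 centers, which already hold their aryl groups in the favoured 2,4-cis diequatorial arrangement, are not epimerised.

Step 12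
Reactants: 17 flavan-3-one
Product: 18 (2S,3S)-2,3-cis-3,4-cis-3',4'-bis(benzyloxy)-5,7-bis(DBB-oxy)-4-(lower unit-8-yl)flavan-3-ol (all-cis upper unit)
Conditions: Li[HB(s-Bu)3], THF, −78 °C
Reagents that add atoms: none
Why: Diastereoselective ketone reduction with a bulky trialkylborohydride, which should attack the flavan-3-one along the equatorial trajectory as in the known conversion of 2,3-trans into 2,3-cis flavan-3-ols and so gives the axial C3 alcohol cis to both flanking aryl groups, setting C3.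

Step 13
Reactants: 18 all-cis bis-silyl ether
Product: 19 benzyl-type-protected ent-epicatechin-(4β→8)-epicatechin-4β-ol with free C3 (upper) and C3, C4 (lower) hydroxyls
Conditions: Bu4NF, THF, 0 → 23 °C
Reagents that add atoms: none
Why: Fluoride-mediated cleavage of the two silyl ethers driven by Si–F bond formation, under conditions that leave the benzylic ethers and all stereocenters untouched.

Step 14
Reactants: 19 benzyl-type-protected triol
Product: 20 ent-epicatechin-(4β→8)-epicatechin-4β-ol (target)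
Conditions: H2 (1 atm), Pd(OH)2/C, NaHCO3 (trace), EtOAc–MeOH, 23 °C
Reagents that add atoms: none
Why: Catalytic hydrogenolysis of all benzylic aryl ethers (ten benzyl groups and the two 3,4-dioxygenated benzyl groups on O5 and O7 of the upper unit) under neutral, buffered conditions, in which the more hindered secondary C2–O1 bonds and the C4 hydroxyl of the lower unit should persist as they do in related flavan deprotections.

Compound list
1 | 2',4',6'-trihydroxyacetophenone | CC(=O)c1c(O)cc(O)cc1O | starting material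
2 | 3,4-bis(benzyloxy)benzyl chloride | ClCc1ccc(OCc2ccccc2)c(OCc2ccccc2)c1 | starting material
3 | 1-{2,4,6-tris[(3,4-bis(benzyloxy)phenyl)methoxy]phenyl}ethan-1-one | CC(=O)c1c(OCc2ccc(OCc3ccccc3)c(OCc3ccccc3)c2)cc(OCc2ccc(OCc3ccccc3)c(OCc3ccccc3)c2)cc1OCc1ccc(OCc2ccccc2)c(OCc2ccccc2)c1 | intermediate
4 | 4,4,4-trifluoro-1-[2,4,6-tris(DBB-oxy)phenyl]butane-1,3-dione | O=C(CC(=O)C(F)(F)F)c1c(OCc2ccc(OCc3ccccc3)c(OCc3ccccc3)c2)cc(OCc2ccc(OCc3ccccc3)c(OCc3ccccc3)c2)cc1OCc1ccc(OCc2ccccc2)c(OCc2ccccc2)c1 | intermediate (not isolated)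
5 | 2-diazo-1-[2,4,6-tris(DBB-oxy)phenyl]ethan-1-one | [N-]=[N+]=CC(=O)c1c(OCc2ccc(OCc3ccccc3)c(OCc3ccccc3)c2)cc(OCc2ccc(OCc3ccccc3)c(OCc3ccccc3)c2)cc1OCc1ccc(OCc2ccccc2)c(OCc2ccccc2)c1 | intermediate
6 | (2R)-2-[3,4-bis(benzyloxy)phenyl]-5,7-bis(DBB-oxy)chroman-4-one | c1(OCc3ccc(OCc4ccccc4)c(OCc4ccccc4)c3)cc(OCc3ccc(OCc4ccccc4)c(OCc4ccccc4)c3)c2c(c1)O[C@@H](c3ccc(OCc4ccccc4)c(OCc4ccccc4)c3)CC2=O | intermediate
7 | (−)-epicatechin (2R,3R) | Oc1cc(O)c2c(c1)O[C@H](c1ccc(O)c(O)c1)[C@H](O)C2 | starting material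
8 | 5,7,3',4'-tetra-O-benzyl-(−)-epicatechin | c1c(OCc3ccccc3)cc(OCc3ccccc3)c2c1O[C@H](c3ccc(OCc4ccccc4)c(OCc4ccccc4)c3)[C@H](O)C2 | intermediate
9 | 8-bromo-5,7,3',4'-tetra-O-benzyl-(−)-epicatechin | Brc1c(OCc3ccccc3)cc(OCc3ccccc3)c2c1O[C@H](c3ccc(OCc4ccccc4)c(OCc4ccccc4)c3)[C@H](O)C2 | intermediate
10 | 8-bromo-5,7,3',4'-tetra-O-benzylepicatechin-4β-ol (2R,3R,4S) | Brc1c(OCc3ccccc3)cc(OCc3ccccc3)c2c1O[C@H](c3ccc(OCc4ccccc4)c(OCc4ccccc4)c3)[C@H](O)[C@H]2O | intermediate
11 | 8-bromo-5,7,3',4'-tetra-O-benzyl-3,4-bis-O-TBS-epicatechin-4β-ol | Brc1c(OCc3ccccc3)cc(OCc3ccccc3)c2c1O[C@H](c3ccc(OCc4ccccc4)c(OCc4ccccc4)c3)[C@H](O[Si](C)(C)C(C)(C)C)[C@H]2O[Si](C)(C)C(C)(C)C | intermediate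
12 | 8-lithio-5,7,3',4'-tetra-O-benzyl-3,4-bis-O-TBS-epicatechin-4β-ol | [Li]c1c(OCc3ccccc3)cc(OCc3ccccc3)c2c1O[C@H](c3ccc(OCc4ccccc4)c(OCc4ccccc4)c3)[C@H](O[Si](C)(C)C(C)(C)C)[C@H]2O[Si](C)(C)C(C)(C)C | intermediate (not isolated)
13 | (2R)-4-(lower unit-8-yl)flavan-4-ol, C4 epimers | c1(OCc3ccc(OCc4ccccc4)c(OCc4ccccc4)c3)cc(OCc3ccc(OCc4ccccc4)c(OCc4ccccc4)c3)c2c(c1)O[C@@H](c3ccc(OCc4ccccc4)c(OCc4ccccc4)c3)CC2(O)c5c(OCc7ccccc7)cc(OCc7ccccc7)c6c5O[C@H](c7ccc(OCc8ccccc8)c(OCc8ccccc8)c7)[C@H](O[Si](C)(C)C(C)(C)C)[C@H]6O[Si](C)(C)C(C)(C)C | intermediate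
14 | (2R)-4-(lower unit-8-yl)flav-3-ene | c1(OCc3ccc(OCc4ccccc4)c(OCc4ccccc4)c3)cc(OCc3ccc(OCc4ccccc4)c(OCc4ccccc4)c3)c2c(c1)O[C@@H](c3ccc(OCc4ccccc4)c(OCc4ccccc4)c3)C=C2c5c(OCc7ccccc7)cc(OCc7ccccc7)c6c5O[C@H](c7ccc(OCc8ccccc8)c(OCc8ccccc8)c7)[C@H](O[Si](C)(C)C(C)(C)C)[C@H]6O[Si](C)(C)C(C)(C)C | intermediate
15 | C3 alkylborane from 14 (boron trans to the C2 aryl, C4 aryl cis to it) | c1(OCc3ccc(OCc4ccccc4)c(OCc4ccccc4)c3)cc(OCc3ccc(OCc4ccccc4)c(OCc4ccccc4)c3)c2c(c1)O[C@@H](c3ccc(OCc4ccccc4)c(OCc4ccccc4)c3)[C@H](B)[C@H]2c5c(OCc7ccccc7)cc(OCc7ccccc7)c6c5O[C@H](c7ccc(OCc8ccccc8)c(OCc8ccccc8)c7)[C@H](O[Si](C)(C)C(C)(C)C)[C@H]6O[Si](C)(C)C(C)(C)C | intermediate (not isolated)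
16 | (2S,3R)-2,3-trans-3,4-trans-4-(lower unit-8-yl)flavan-3-ol | c1(OCc3ccc(OCc4ccccc4)c(OCc4ccccc4)c3)cc(OCc3ccc(OCc4ccccc4)c(OCc4ccccc4)c3)c2c(c1)O[C@@H](c3ccc(OCc4ccccc4)c(OCc4ccccc4)c3)[C@H](O)[C@H]2c5c(OCc7ccccc7)cc(OCc7ccccc7)c6c5O[C@H](c7ccc(OCc8ccccc8)c(OCc8ccccc8)c7)[C@H](O[Si](C)(C)C(C)(C)C)[C@H]6O[Si](C)(C)C(C)(C)C | intermediate
17 | (2S)-2,4-cis-4-(lower unit-8-yl)flavan-3-one | c1(OCc3ccc(OCc4ccccc4)c(OCc4ccccc4)c3)cc(OCc3ccc(OCc4ccccc4)c(OCc4ccccc4)c3)c2c(c1)O[C@@H](c3ccc(OCc4ccccc4)c(OCc4ccccc4)c3)C(=O)[C@H]2c5c(OCc7ccccc7)cc(OCc7ccccc7)c6c5O[C@H](c7ccc(OCc8ccccc8)c(OCc8ccccc8)c7)[C@H](O[Si](C)(C)C(C)(C)C)[C@H]6O[Si](C)(C)C(C)(C)C | intermediate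
18 | (2S,3S)-2,3-cis-3,4-cis-4-(lower unit-8-yl)flavan-3-ol, bis-TBS ether | c1(OCc3ccc(OCc4ccccc4)c(OCc4ccccc4)c3)cc(OCc3ccc(OCc4ccccc4)c(OCc4ccccc4)c3)c2c(c1)O[C@@H](c3ccc(OCc4ccccc4)c(OCc4ccccc4)c3)[C@@H](O)[C@H]2c5c(OCc7ccccc7)cc(OCc7ccccc7)c6c5O[C@H](c7ccc(OCc8ccccc8)c(OCc8ccccc8)c7)[C@H](O[Si](C)(C)C(C)(C)C)[C@H]6O[Si](C)(C)C(C)(C)C | intermediate
19 | benzyl-type-protected ent-epicatechin-(4β→8)-epicatechin-4β-ol (free aliphatic hydroxyls) | c1(OCc3ccc(OCc4ccccc4)c(OCc4ccccc4)c3)cc(OCc3ccc(OCc4ccccc4)c(OCc4ccccc4)c3)c2c(c1)O[C@@H](c3ccc(OCc4ccccc4)c(OCc4ccccc4)c3)[C@@H](O)[C@H]2c5c(OCc7ccccc7)cc(OCc7ccccc7)c6c5O[C@H](c7ccc(OCc8ccccc8)c(OCc8ccccc8)c7)[C@H](O)[C@H]6O | intermediate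
20 | ent-epicatechin-(4β→8)-epicatechin-4β-ol | Oc1cc(O)c2c(c1)O[C@@H](c1ccc(O)c(O)c1)[C@@H](O)[C@H]2c1c(O)cc(O)c2c1O[C@H](c1ccc(O)c(O)c1)[C@H](O)[C@H]2O | target

Total step count: 14 (steps 1–3 for the flavanone, 4–7 for the lower unit, 8–14 after the union).
Longest linear sequence: 11 steps (7 → 20 through steps 4–14).

Steps most likely to fail

Step 3. The carbenoid may be diverted into oxonium ylide formation at O1 and a [1,2]-benzyl shift instead of C–H insertion, or the enantioselection may be poor. Fallback, setting out from 3: the potassium enolate of 3 (KN(SiMe3)2, THF, −78 °C) is O-acetylated with Ac2O to give the enol acetate F1. Oxidative C–H cleavage of an ortho benzylic ether with DDQ (1.1 equiv, 2,6-dichloropyridine, LiClO4, ClCH2CH2Cl, 23 °C) generates the O1-oxocarbenium ion, which the enol acetate traps at C3 to close the same C2–C3 bond. This gives the racemic flavanone, 6 together with its enantiomer, the (2S)-flavanone F2. Kinetic resolution by asymmetric transfer hydrogenation (RhCl[(S,S)-TsDPEN](C5Me5) or its antipode, whichever reduces the 2S ketone faster; HCO2H–Et3N, EtOAc) converts F2 into the (2S,4S)-2,4-cis-flavan-4-ol F3 and leaves 6, at which the route is rejoined.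

Step 8. The hindered aryllithium may deprotonate C3 instead of adding to C4, and the resulting enolate may open ring C with loss of the C2 configuration. Fallback, setting out from 6: Tf2O and 2,6-di-tert-butyl-4-methylpyridine (CH2Cl2, 0 °C) convert the ketone without strong base into the enol triflate F4. The aryllithium 12 is transmetalated with ZnCl2 to the arylzinc chloride F5. Negishi coupling (Pd(P(t-Bu)3)2, THF–NMP, 60 °C) then forms the C4–C8 bond directly and comes back to the route at 14.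

Step 14. The benzylic C4 hydroxyl of the lower unit may be lost by over-hydrogenolysis, or the freed flavan-3,4-diol may self-condense if traces of acid form. Fallback, setting out from 18: hydrogenolysis (H2, Pd(OH)2/C, EtOAc–MeOH) is run while both silyl ethers still shield the C3 and C4 oxygens of the lower unit, giving the bis-silyl ether of the target F6. Near-neutral fluoride (Et3N·3HF, THF, 23 °C) then removes the silyl groups and arrives at 20.

Further compounds
F1 | step 3 | 1-[2,4,6-tris(DBB-oxy)phenyl]vinyl acetate | C=C(OC(C)=O)c1c(OCc2ccc(OCc3ccccc3)c(OCc3ccccc3)c2)cc(OCc2ccc(OCc3ccccc3)c(OCc3ccccc3)c2)cc1OCc1ccc(OCc2ccccc2)c(OCc2ccccc2)c1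
F2 | step 3 | (2S)-2-[3,4-bis(benzyloxy)phenyl]-5,7-bis(DBB-oxy)chroman-4-one | c1(OCc3ccc(OCc4ccccc4)c(OCc4ccccc4)c3)cc(OCc3ccc(OCc4ccccc4)c(OCc4ccccc4)c3)c2c(c1)O[C@H](c3ccc(OCc4ccccc4)c(OCc4ccccc4)c3)CC2=O
F3 | step 3 | (2S,4S)-2-[3,4-bis(benzyloxy)phenyl]-5,7-bis(DBB-oxy)chroman-4-ol (2,4-cis) | c1(OCc3ccc(OCc4ccccc4)c(OCc4ccccc4)c3)cc(OCc3ccc(OCc4ccccc4)c(OCc4ccccc4)c3)c2c(c1)O[C@H](c3ccc(OCc4ccccc4)c(OCc4ccccc4)c3)C[C@@H]2O
F4 | step 8 | (2R)-2-[3,4-bis(benzyloxy)phenyl]-5,7-bis(DBB-oxy)-2H-chromen-4-yl trifluoromethanesulfonate | c1(OCc3ccc(OCc4ccccc4)c(OCc4ccccc4)c3)cc(OCc3ccc(OCc4ccccc4)c(OCc4ccccc4)c3)c2c(c1)O[C@@H](c3ccc(OCc4ccccc4)c(OCc4ccccc4)c3)C=C2OS(=O)(=O)C(F)(F)F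
F5 | step 8 | [5,7,3',4'-tetra-O-benzyl-3,4-bis-O-TBS-epicatechin-4β-ol-8-yl]zinc chloride | Cl[Zn]c1c(OCc3ccccc3)cc(OCc3ccccc3)c2c1O[C@H](c3ccc(OCc4ccccc4)c(OCc4ccccc4)c3)[C@H](O[Si](C)(C)C(C)(C)C)[C@H]2O[Si](C)(C)C(C)(C)C
F6 | step 14 | ent-epicatechin-(4β→8)-epicatechin-4β-ol with TBS ethers on the C3 and C4 hydroxyls of the lower unit | Oc1cc(O)c2c(c1)O[C@@H](c1ccc(O)c(O)c1)[C@@H](O)[C@H]2c1c(O)cc(O)c2c1O[C@H](c1ccc(O)c(O)c1)[C@H](O[Si](C)(C)C(C)(C)C)[C@H]2O[Si](C)(C)C(C)(C)C
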